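**Strategy.** The route rests on opening ring C of the upper (epicatechin) unit at its aryl ether bond O1–C8a. Ring A of that unit carries oxygen at C5, C7 and C8a in a 1,3,5 pattern, so it is brought in as a 2,4,6-trifluorophenyl group whose two ortho fluorines are equivalent. The precursor is an acyclic 2-benzyloxy-1,3-diol whose C2 and C3 stereocentres (flavan numbering) come from an Evans syn-glycolate aldol. In one operation the C2 alkoxide displaces an ortho fluorine, closing ring C with retention (2,3-cis), and two benzyl oxides replace the remaining fluorines. The flavan-3,4-diol ether formed is ionised at C4 and joined to C8 of benzylated epiafzelechin; hydrogenolysis ends the route.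

Key step: step 6

Remark on the chemistry: (−)-epiafzelechin (15) is assumed to be bought as the isolated natural product; all other starting materials are catalogue chemicals.

**Step 1**
Reactants: 1 (S)-4-benzyl-1,3-oxazolidin-2-one; 2 (benzyloxy)acetyl chloride
Product: 3 (S)-4-benzyl-3-[(benzyloxy)acetyl]-1,3-oxazolidin-2-one
Conditions: n-BuLi, THF, −78 °C; then 2, −78 to 0 °C
Reagents that add atoms: none
Why: N-acylation of the lithiated oxazolidinone by the acid chloride is the standard loading of an Evans auxiliary and creates no stereocentre.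

**Step 2**
Reactants: 3 glycolate imide; 4 3,4-bis(benzyloxy)benzaldehyde
Product: 6 (4S)-4-benzyl-3-[(2S,3R)-2-(benzyloxy)-3-[3,4-bis(benzyloxy)phenyl]-3-hydroxypropanoyl]-1,3-oxazolidin-2-one, via dibutylboron Z-enolate 5 (not isolated)
Conditions: Bu2BOTf, Et3N, CH2Cl2, −78 to 0 °C; then 4, −78 to 0 °C; H2O2, pH 7 buffer, MeOH
Reagents that add atoms: none
Why: Evans boron aldol, in which the Z-enolate reacts through a closed chair transition state on the face away from the auxiliary benzyl group, so the syn adduct should form with both new stereocentres (later C2 and C3 of the upper unit) set by the auxiliary.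

**Step 3**
Reactants: 6 syn-aldol adduct
Product: 7 (2S,3R)-2-(benzyloxy)-3-[3,4-bis(benzyloxy)phenyl]-3-hydroxy-N-methoxy-N-methylpropanamide
Conditions: MeNHOMe·HCl, AlMe3, CH2Cl2, −20 to 0 °C
Reagents that add atoms: N,O-dimethylhydroxylamine hydrochloride, CNOC.Cl
Why: Weinreb amide formation by aluminium amide transamination of the aldol imide, assisted by the free β-hydroxyl, should release the auxiliary without touching either stereocentre.

**Step 4**
Reactants: 7 Weinreb amide; 8 1,3,5-trifluorobenzene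
Product: 10 (2S,3R)-2-(benzyloxy)-3-[3,4-bis(benzyloxy)phenyl]-3-hydroxy-1-(2,4,6-trifluorophenyl)propan-1-one, via 2,4,6-trifluorophenyllithium 9 (not isolated)
Conditions: 8, n-BuLi, THF, −78 °C; then 7, −78 °C; AcOH quench at −78 °C
Reagents that add atoms: none
Why: Deprotonative lithiation of 8 between two fluorines followed by acyl substitution on the Weinreb amide (the first equivalent deprotonates the hydroxyl) should stop at the ketone, because the chelated tetrahedral adduct survives until the cold acidic quench; no stereocentre is formed.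

**Step 5**
Reactants: 10 β-hydroxy ketone
Product: 11 (1R,2S,3R)-2-(benzyloxy)-3-[3,4-bis(benzyloxy)phenyl]-1-(2,4,6-trifluorophenyl)propane-1,3-diol
Conditions: Me4NBH(OAc)3, MeCN/AcOH, −20 °C
Reagents that add atoms: none
Why: Evans–Saksena reduction, with hydride delivered inside the alkoxyborohydride formed at the β-hydroxyl, should give the 1,3-anti diol under acidic conditions that cannot trigger fluoride displacement; the new carbinol centre (later C4) is planarised in step 8, so its configuration is not critical.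

**Step 6**
Reactants: 11 trifluorophenyl diol
Product: 14 (2R,3R,4R)-3,5,7-tris(benzyloxy)-2-[3,4-bis(benzyloxy)phenyl]-3,4-dihydro-2H-chromen-4-ol, via 5,7-difluorochroman-4-ol 12 (not isolated), via 7-benzyloxy-5-fluorochroman-4-ol 13 (not isolated)
Conditions: KOtBu, DMSO, 25 °C; then BnOH, KOtBu, 100 °C
Reagents that add atoms: benzyl alcohol, OCc1ccccc1
Why: Addition–elimination (SNAr): the potassium alkoxide at the carbinol next to the catechol ring (future O1) adds to an ortho C–F carbon of the trifluorophenyl ring (future C8a) and fluoride leaves, after which benzyl oxide replaces the C7 and C5 fluorines of 12 and 13 in the same way, each fluorine being activated by the inductive pull of the meta fluorines and meta oxygens. The closest known reactions are the intramolecular SNAr etherification of ortho-fluoroaryl alkanols to chromans and the stepwise alkoxide substitution of 1,3,5-trifluorobenzene. Ring C closes in a 6-exo-trig mode. No stereocentre is created, and because the benzylic C2–O bond is never broken the syn relationship of the aldol adduct should be carried over unchanged as the 2,3-cis (epi) configuration. The step needs the C2 oxygen alone to close the ring and must give no regioisomer: the C3 oxygen is a benzyl ether, the C4 alkoxide could only form a four-membered ring, the two ortho fluorines are equivalent by rotation about the aryl–C4 bond, and running the ring closure before benzyl alcohol is added keeps an ortho fluorine available.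

**Step 7**
Reactants: 15 (−)-epiafzelechin
Product: 16 (2R,3R)-5,7-bis(benzyloxy)-2-[4-(benzyloxy)phenyl]-3,4-dihydro-2H-chromen-3-ol
Conditions: BnBr, K2CO3, DMF, 0 to 25 °C
Reagents that add atoms: benzyl bromide, BrCc1ccccc1
Why: Williamson etherification in which carbonate deprotonates only the three phenols, so the secondary 3-hydroxyl should stay free and no stereocentre is touched.

**Step 8**
Reactants: 14 flavan-3,4-diol ether; 16 tri-O-benzyl-epiafzelechin (three equivalents)
Product: 17 3,5,7,3',4'-penta-O-benzyl-epicatechin-(4β→8)-5,7,4'-tri-O-benzyl-epiafzelechin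
Conditions: TMSOTf (cat.), 4 Å molecular sieves, CH2Cl2, −78 °C; Et3N quench
Reagents that add atoms: none
Why: Lewis-acid-promoted Friedel–Crafts alkylation through the ring-A-stabilised flavan-4-yl cation, which the more nucleophilic C8 of 16 (in excess to suppress oligomers) should capture on the face anti to the cis 2-aryl and 3-benzyloxy groups, setting C4 as 4β (3,4-trans).

**Step 9**
Reactants: 17 octa-O-benzyl dimer
Product: 18 epicatechin-(4β→8)-epiafzelechin (target)
Conditions: H2 (1 atm), Pd(OH)2/C, THF/MeOH/H2O, 25 °C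
Reagents that add atoms: none
Why: Catalytic hydrogenolysis should cleave all eight benzyl ethers under neutral conditions that leave the acid-labile interflavan bond and all five stereocentres untouched.

**Compound list**

1 | (S)-4-benzyl-1,3-oxazolidin-2-one | O=C1N[C@@H](Cc2ccccc2)CO1 | starting material
2 | (benzyloxy)acetyl chloride | O=C(Cl)COCc1ccccc1 | starting material
3 | (S)-4-benzyl-3-[(benzyloxy)acetyl]-1,3-oxazolidin-2-one | O=C(COCc1ccccc1)N1[C@@H](Cc2ccccc2)COC1=O | intermediate
4 | 3,4-bis(benzyloxy)benzaldehyde | O=Cc1ccc(OCc2ccccc2)c(OCc2ccccc2)c1 | starting material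
5 | dibutylboron Z-enolate of 3 (formed in the flask) | CCCCB(CCCC)O/C(=C\OCc1ccccc1)N1[C@@H](Cc2ccccc2)COC1=O | intermediate
6 | (4S)-4-benzyl-3-[(2S,3R)-2-(benzyloxy)-3-[3,4-bis(benzyloxy)phenyl]-3-hydroxypropanoyl]-1,3-oxazolidin-2-one | O[C@H](c1ccc(OCc2ccccc2)c(OCc2ccccc2)c1)[C@H](OCc1ccccc1)C(=O)N1[C@@H](Cc2ccccc2)COC1=O | intermediate
7 | (2S,3R)-2-(benzyloxy)-3-[3,4-bis(benzyloxy)phenyl]-3-hydroxy-N-methoxy-N-methylpropanamide | O[C@H](c1ccc(OCc2ccccc2)c(OCc2ccccc2)c1)[C@H](OCc1ccccc1)C(=O)N(C)OC | intermediate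
8 | 1,3,5-trifluorobenzene | Fc1cc(F)cc(F)c1 | starting material
9 | 2,4,6-trifluorophenyllithium (formed in the flask) | [Li]c1c(F)cc(F)cc1F | intermediate
10 | (2S,3R)-2-(benzyloxy)-3-[3,4-bis(benzyloxy)phenyl]-3-hydroxy-1-(2,4,6-trifluorophenyl)propan-1-one | O[C@H](c1ccc(OCc2ccccc2)c(OCc2ccccc2)c1)[C@H](OCc1ccccc1)C(=O)c1c(F)cc(F)cc1F | intermediate
11 | (1R,2S,3R)-2-(benzyloxy)-3-[3,4-bis(benzyloxy)phenyl]-1-(2,4,6-trifluorophenyl)propane-1,3-diol | O[C@H](c1ccc(OCc2ccccc2)c(OCc2ccccc2)c1)[C@H](OCc1ccccc1)[C@H](O)c1c(F)cc(F)cc1F | intermediate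
12 | (2R,3R,4R)-3-(benzyloxy)-2-[3,4-bis(benzyloxy)phenyl]-5,7-difluoro-3,4-dihydro-2H-chromen-4-ol (formed in the flask) | O1[C@H](c2ccc(OCc3ccccc3)c(OCc3ccccc3)c2)[C@H](OCc2ccccc2)[C@H](O)c2c(F)cc(F)cc12 | intermediate
13 | (2R,3R,4R)-3,7-bis(benzyloxy)-2-[3,4-bis(benzyloxy)phenyl]-5-fluoro-3,4-dihydro-2H-chromen-4-ol (formed in the flask; the less hindered C7 fluorine is expected to react first) | O1[C@H](c2ccc(OCc3ccccc3)c(OCc3ccccc3)c2)[C@H](OCc2ccccc2)[C@H](O)c2c(F)cc(OCc3ccccc3)cc12 | intermediate
14 | (2R,3R,4R)-3,5,7-tris(benzyloxy)-2-[3,4-bis(benzyloxy)phenyl]-3,4-dihydro-2H-chromen-4-ol | O1[C@H](c2ccc(OCc3ccccc3)c(OCc3ccccc3)c2)[C@H](OCc2ccccc2)[C@H](O)c2c(OCc3ccccc3)cc(OCc3ccccc3)cc12 | intermediate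
15 | (−)-epiafzelechin, (2R,3R)-2-(4-hydroxyphenyl)-3,4-dihydro-2H-chromene-3,5,7-triol | Oc1ccc([C@H]2Oc3cc(O)cc(O)c3C[C@H]2O)cc1 | starting material
16 | (2R,3R)-5,7-bis(benzyloxy)-2-[4-(benzyloxy)phenyl]-3,4-dihydro-2H-chromen-3-ol | c1ccccc1COc1ccc([C@H]2Oc3cc(OCc4ccccc4)cc(OCc4ccccc4)c3C[C@H]2O)cc1 | intermediate
17 | 3,5,7,3',4'-penta-O-benzyl-epicatechin-(4β→8)-5,7,4'-tri-O-benzyl-epiafzelechin (upper unit 2R,3R,4R; lower unit 2R,3R) | c1ccccc1COc1ccc([C@H]2Oc3c(c(OCc4ccccc4)cc(OCc4ccccc4)c3[C@H]3c4c(OCc5ccccc5)cc(OCc5ccccc5)cc4O[C@H](c4ccc(OCc5ccccc5)c(OCc5ccccc5)c4)[C@@H]3OCc3ccccc3)C[C@H]2O)cc1 | intermediate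
18 | CNP0299023.1, epicatechin-(4β→8)-epiafzelechin (upper unit 2R,3R,4R; lower unit 2R,3R) | Oc1ccc([C@H]2Oc3c(c(O)cc(O)c3[C@H]3c4c(O)cc(O)cc4O[C@H](c4ccc(O)c(O)c4)[C@@H]3O)C[C@H]2O)cc1 | target

**Step count and risks**

Total step count: 9. Longest linear sequence: 8 steps (steps 1 to 6, then 8 and 9); step 7 is the one-step side branch.

Most likely to fail, in this order:

Step 6. The last fluorine, at C5, sits next to the C4 alkoxide and between two meta oxygens, so the cascade may stall at 13. Benzyl oxide may also attack the ring before the ring closure is complete. The fallback sets out from 7 and replaces fluoride displacement by a copper-catalysed Ullmann etherification on a ring A that already carries both benzyloxy groups: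
- Commercial 1,3-bis(benzyloxy)-5-bromobenzene is iodinated ortho to bromine (NIS, MeCN) to give 1,5-bis(benzyloxy)-3-bromo-2-iodobenzene F1.
- Iodine–magnesium exchange (iPrMgCl·LiCl, THF, −40 °C) gives [2,4-bis(benzyloxy)-6-bromophenyl]magnesium chloride F2.
- F2 (excess, −40 to −20 °C) acylates on 7 to give the bromo ketone F3.
- Reduction as in step 5 (Me4NBH(OAc)3, MeCN/AcOH) gives the bromo diol F4.
- CuI, 1,10-phenanthroline, Cs2CO3, toluene, 110 °C then closes the same O1–C8a bond with retention at C2 and comes back to the route at 14.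

Step 8. The cation from 14 may alkylate a second molecule of 14 or the product (chain growth to oligomers), or attack C6 instead of C8 of 16. The fallback sets out from 14 and caps its own nucleophilic position with bromine. NBS (CH2Cl2, −40 °C) should brominate C8 to give the 8-bromo electrophile F5. F5 is coupled with one equivalent of 16 under TMSOTf to give the 8-bromo dimer F6. Hydrogenolysis with H2, Pd(OH)2/C and Et3N removes the bromine together with the benzyl groups and comes back to the route at 18.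

Step 4. Aryllithium 9 may lose lithium fluoride before it adds. The lithium alkoxide of 7 may undergo retro-aldol cleavage. The alkoxide may also cyclise onto the activated ortho fluorine of the ketone during the quench. The fallback sets out from 7, masks the hydroxyl and uses a more robust arylmagnesium reagent made by halogen–metal exchange. TESCl and imidazole in DMF give the triethylsilyl ether F7. 1-Bromo-2,4,6-trifluorobenzene with iPrMgCl·LiCl (THF, −20 °C) gives (2,4,6-trifluorophenyl)magnesium chloride F8, which adds to F7 to give the silylated ketone F9. HF·pyridine in THF at 0 °C removes the silyl group under acidic conditions and comes back to the route at 10.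

**Further compounds**

F1 | step 6 | 1,5-bis(benzyloxy)-3-bromo-2-iodobenzene | Brc1cc(OCc2ccccc2)cc(OCc2ccccc2)c1I
F2 | step 6 | [2,4-bis(benzyloxy)-6-bromophenyl]magnesium chloride | Cl[Mg]c1c(Br)cc(OCc2ccccc2)cc1OCc1ccccc1
F3 | step 6 | (2S,3R)-2-(benzyloxy)-1-[2,4-bis(benzyloxy)-6-bromophenyl]-3-[3,4-bis(benzyloxy)phenyl]-3-hydroxypropan-1-one | O[C@H](c1ccc(OCc2ccccc2)c(OCc2ccccc2)c1)[C@H](OCc1ccccc1)C(=O)c1c(Br)cc(OCc2ccccc2)cc1OCc1ccccc1
F4 | step 6 | (1R,2S,3R)-2-(benzyloxy)-1-[2,4-bis(benzyloxy)-6-bromophenyl]-3-[3,4-bis(benzyloxy)phenyl]propane-1,3-diol | O[C@H](c1ccc(OCc2ccccc2)c(OCc2ccccc2)c1)[C@H](OCc1ccccc1)[C@H](O)c1c(Br)cc(OCc2ccccc2)cc1OCc1ccccc1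
F5 | step 8 | (2R,3R,4R)-3,5,7-tris(benzyloxy)-2-[3,4-bis(benzyloxy)phenyl]-8-bromo-3,4-dihydro-2H-chromen-4-ol | O1[C@H](c2ccc(OCc3ccccc3)c(OCc3ccccc3)c2)[C@H](OCc2ccccc2)[C@H](O)c2c(OCc3ccccc3)cc(OCc3ccccc3)c(Br)c12
F6 | step 8 | 8-bromo-3,5,7,3',4'-penta-O-benzyl-epicatechin-(4β→8)-5,7,4'-tri-O-benzyl-epiafzelechin | c1ccccc1COc1ccc([C@H]2Oc3c(c(OCc4ccccc4)cc(OCc4ccccc4)c3[C@H]3c4c(OCc5ccccc5)cc(OCc5ccccc5)c(Br)c4O[C@H](c4ccc(OCc5ccccc5)c(OCc5ccccc5)c4)[C@@H]3OCc3ccccc3)C[C@H]2O)cc1
F7 | step 4 | (2S,3R)-2-(benzyloxy)-3-[3,4-bis(benzyloxy)phenyl]-N-methoxy-N-methyl-3-[(triethylsilyl)oxy]propanamide | CC[Si](CC)(CC)O[C@H](c1ccc(OCc2ccccc2)c(OCc2ccccc2)c1)[C@H](OCc1ccccc1)C(=O)N(C)OC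
F8 | step 4 | (2,4,6-trifluorophenyl)magnesium chloride | Cl[Mg]c1c(F)cc(F)cc1F
F9 | step 4 | (2S,3R)-2-(benzyloxy)-3-[3,4-bis(benzyloxy)phenyl]-3-[(triethylsilyl)oxy]-1-(2,4,6-trifluorophenyl)propan-1-one | CC[Si](CC)(CC)O[C@H](c1ccc(OCc2ccccc2)c(OCc2ccccc2)c1)[C@H](OCc1ccccc1)C(=O)c1c(F)cc(F)cc1F
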